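The dearomatized acylphloroglucinol carbocycle (ring A) is cut across two opposite bonds into a ketone-derived C–C(O)–C(CH3)2 unit and a malonyl C(=O)–CH2–C(O) unit. The key step is an Effenberger-type [3+3] α,α′-annulation: a regiodefined acyclic silyl enol ether is C-acylated twice by malonyl dichloride, forming in one operation the C(CH3)2–C(=O) bond and the bond between the enolic C(OH) carbon and the ring carbon that later carries the pyran CH2. It exploits the 1,3,5-oxygenation of ring A and its quaternary gem-dimethyl carbon, which blocks pyranone formation. C-acylation and an oxidative ortho-quinone methide hetero-Diels–Alder reaction with (−)-β-caryophyllene (pyran ring B) finish the route.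

Key step: step 2

Assumption: compounds 6, 8, 9 and 11 are drawn as single tautomers of equilibrating keto–enol mixtures, and 6 and 8 are racemic at the enolizable methyl-bearing ring carbon.

Step 1
Reactants: 1 2-methylpent-1-en-3-one; 2 triethylsilane
Product: 3 triethyl[(2-methylpent-2-en-3-yl)oxy]silane
Conditions: Et3SiH, RhCl(PPh3)3 (cat.), PhH, 50 °C
Reagents that add atoms: triethylsilane, CC[SiH](CC)CC
Why: Rhodium-catalysed 1,4-hydrosilylation of the enone delivers hydrogen to the terminal CH2 and silicon to oxygen, so the tetrasubstituted silyl enol ether should form regiospecifically, which enolization of ethyl isopropyl ketone would not secure.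

Step 2
Reactants: 3 triethyl[(2-methylpent-2-en-3-yl)oxy]silane; 4 malonyl dichloride
Product: 6 2,4,4-trimethylcyclohexane-1,3,5-trione, via keto acid chloride 5 (not isolated)
Conditions: ClCOCH2COCl, Et2O, −20 °C to rt; then aq KOH, BnEt3NCl; then aq HCl
Reagents that add atoms: malonyl dichloride, O=C(Cl)CC(=O)Cl
Why: Enol ether 3 is C-acylated at its isopropylidene carbon by malonyl dichloride (or the chlorocarbonylketene derived from it) with loss of Et3SiCl, giving 5 with the gem-dimethyl carbon already quaternary; HCl-promoted enolization of the ethyl ketone toward its CH2 then lets that enol carbon attack the acid chloride (or the derived acylketene) to close the carbocycle, and the acidic trione is taken up as its potassium salt on the basic quench. The closest known reaction type is the Effenberger cyclization, the α,α′-annulation of methyl or silyl enol ethers of ketones with malonyl dichloride that builds the cyclohexane-1,3,5-trione ring of bicyclo[3.3.1]nonane-2,4,9-triones. The one ring formed closes in a 6-(enolendo)-exo-trig mode. No stereocentre has to be controlled, because the methyl-bearing ring carbon of 6 is enolizable and becomes sp2 in the following intermediates. The step needs the first acylation to occur at the isopropylidene carbon, which the regiodefined enol ether from step 1 secures. It also needs closure through carbon and not oxygen, which the quaternary gem-dimethyl carbon favours: it blocks aromatization to a 4-hydroxy-2-pyranone and leaves O-closure only as a reversible enol lactone, whereas C-closure ends in the stabilized vinylogous acid.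

Step 3
Reactants: 6 2,4,4-trimethylcyclohexane-1,3,5-trione; 7 (2S)-2-methylbutanoic acid
Product: 9 3,5-dihydroxy-4,6,6-trimethyl-2-[(2S)-2-methylbutanoyl]cyclohexa-2,4-dien-1-one, via enol ester 8 (not isolated)
Conditions: DCC, DMAP, CH2Cl2, 0 °C to rt
Reagents that add atoms: (2S)-2-methylbutanoic acid, CC[C@H](C)C(=O)O
Why: Steglich-type O-acylation of the enolized trione followed by DMAP-mediated O-to-C acyl migration, the usual route to 2-acyl-1,3-diones, should place the acyl group on the unsubstituted CH2 carbon, because only there is the product a chelated, fully enolized β-triketone, and the near-neutral conditions should leave the (S) α-stereocentre intact.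

Step 4
Reactants: 9 3,5-dihydroxy-4,6,6-trimethyl-2-[(2S)-2-methylbutanoyl]cyclohexa-2,4-dien-1-one; 10 (−)-β-caryophyllene
Product: 12 target meroterpenoid CNP0591516.1, via quinone methide 11 (not isolated)
Conditions: 10 (excess), Ag2O, TEMPO (cat.), THF, rt
Reagents that add atoms: (−)-β-caryophyllene, C=C1CC/C=C(C)/CC[C@@H]2[C@@H]1CC2(C)C
Why: Dehydrogenation of the ring methyl gives ortho-quinone methide 11, whose C=CH2/C=O heterodiene (the carbonyl next to the gem-dimethyl carbon, the other oxygen being held in the chelated enol) should add in an inverse-electron-demand hetero-Diels–Alder reaction to the strained E-alkene of 10, with CH2 bonding to the alkene CH (C5) and O to the methyl-bearing C4, suprafacially so that C4–CH3 and C5–H are trans, and the target (4S,5R) configuration arises from attack on the face exposed in the ββ ring conformer (C4 methyl on the side of H-1), the adduct from the other face (αα and βα conformers) being expected alongside, possibly as the larger component, and removed by chromatography.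

Compound list
1 | 2-methylpent-1-en-3-one | C=C(C)C(=O)CC | starting material
2 | triethylsilane | CC[SiH](CC)CC | starting material
3 | triethyl[(2-methylpent-2-en-3-yl)oxy]silane | CCC(O[Si](CC)(CC)CC)=C(C)C | intermediate
4 | malonyl dichloride (propanedioyl dichloride) | O=C(Cl)CC(=O)Cl | starting material
5 | 4,4-dimethyl-3,5-dioxoheptanoyl chloride (not isolated) | CCC(=O)C(C)(C)C(=O)CC(=O)Cl | intermediate
6 | 2,4,4-trimethylcyclohexane-1,3,5-trione (triketo tautomer drawn) | CC1C(=O)CC(=O)C(C)(C)C1=O | intermediate
7 | (2S)-2-methylbutanoic acid | CC[C@H](C)C(=O)O | starting material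
8 | 4,4,6-trimethyl-3,5-dioxocyclohex-1-en-1-yl (2S)-2-methylbutanoate (not isolated) | CC[C@H](C)C(=O)OC1=CC(=O)C(C)(C)C(=O)C1C | intermediate
9 | 3,5-dihydroxy-4,6,6-trimethyl-2-[(2S)-2-methylbutanoyl]cyclohexa-2,4-dien-1-one | CC[C@H](C)C(=O)C1=C(O)C(C)=C(O)C(C)(C)C1=O | intermediate
10 | (−)-β-caryophyllene, (1R,4E,9S)-4,11,11-trimethyl-8-methylidenebicyclo[7.2.0]undec-4-ene | C=C1CC/C=C(C)/CC[C@@H]2[C@@H]1CC2(C)C | starting material
11 | 5-hydroxy-2,2-dimethyl-6-methylidene-4-[(2S)-2-methylbutanoyl]cyclohex-4-ene-1,3-dione (ortho-quinone methide, not isolated) | C=C1C(=O)C(C)(C)C(=O)C(C(=O)[C@@H](C)CC)=C1O | intermediate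
12 | target: ring A (hydroxy-gem-dimethyl-cyclohexadienone bearing the (2S)-2-methylbutanoyl group) fused through dihydropyran ring B (O on the methyl-bearing C4, CH2 on C5) to the nine-membered ring with exocyclic methylene and the trans-fused gem-dimethylcyclobutane; caryophyllane numbering 1R,4S,5R,9S | C=C1CC[C@@H]2CC3=C(O[C@@]2(C)CC[C@@H]2[C@@H]1CC2(C)C)C(C)(C)C(=O)C(C(=O)[C@@H](C)CC)=C3O | target

Total step count: 4
Longest linear sequence: 4 steps (1 → 3 → 6 → 9 → 12)

Steps most likely to fail

Step 2. After the first C-acylation the ring may close through the ketone oxygen to an alkylidene lactone instead of through carbon, or the non-enolizable 1,3-diketone unit of 5 may be cleaved by hydroxide during the quench. The fallback sets out from 3 and returns at 6. Enol ether 3 is C-acylated with methyl 3-chloro-3-oxopropanoate (ZnCl2, CH2Cl2, 0 °C) to give isolable methyl 4,4-dimethyl-3,5-dioxoheptanoate F1. An ester cannot acylate the enol oxygen under these conditions, so treatment with KOtBu (2.2 equiv) in THF should effect a Dieckmann-type closure through the ethyl-ketone enolate with loss of methanol. The same two ring bonds are formed, but in two stages.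

Step 4. Attack on the other face of the caryophyllene alkene may predominate, since the required face is exposed only in the less populated ββ conformer. In addition, the oxidant may consume the quinone methide or the terpene faster than they combine. The fallback sets out from 9 and returns at 12 through 11. Selenenylation of 9 at the methyl-bearing ring carbon (PhSeCl, pyridine, CH2Cl2) gives 5-hydroxy-2,2,6-trimethyl-4-[(2S)-2-methylbutanoyl]-6-(phenylselanyl)cyclohex-4-ene-1,3-dione F2 as both epimers. Oxidation with mCPBA at −78 °C gives the selenoxide 6-(benzeneseleninyl)-5-hydroxy-2,2,6-trimethyl-4-[(2S)-2-methylbutanoyl]cyclohex-4-ene-1,3-dione F3. Addition of 10 and warming triggers syn-elimination toward the only β-hydrogens (the CH3), releasing 11 without a metal oxidant. The cycloaddition can then be run from low temperature upward and in other media to shift the Curtin–Hammett face ratio. This fallback does not guarantee the face selectivity, and separation of the two adducts remains necessary.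

Step 3. The acyl transfer may stop at enol ester 8, or the α-stereocentre may erode through ketene formation from the acyl-DMAP species. The fallback sets out from 7 and returns at 9. Acid 7 is converted with oxalyl chloride (cat. DMF, CH2Cl2) into (2S)-2-methylbutanoyl chloride F4. This is combined with 6 and TiCl4 in CH2Cl2, a Lewis-acid-mediated Friedel–Crafts/Fries-type C-acylation under non-basic conditions.

Further compounds
F1 | step 2 | methyl 4,4-dimethyl-3,5-dioxoheptanoate | CCC(=O)C(C)(C)C(=O)CC(=O)OC
F2 | step 4 | 5-hydroxy-2,2,6-trimethyl-4-[(2S)-2-methylbutanoyl]-6-(phenylselanyl)cyclohex-4-ene-1,3-dione (both epimers at the selenium-bearing carbon) | CC[C@H](C)C(=O)C1=C(O)C(C)([Se]c2ccccc2)C(=O)C(C)(C)C1=O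
F3 | step 4 | 6-(benzeneseleninyl)-5-hydroxy-2,2,6-trimethyl-4-[(2S)-2-methylbutanoyl]cyclohex-4-ene-1,3-dione | CC[C@H](C)C(=O)C1=C(O)C(C)([Se](=O)c2ccccc2)C(=O)C(C)(C)C1=O
F4 | step 3 | (2S)-2-methylbutanoyl chloride | CC[C@H](C)C(=O)Cl
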